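**Retrosynthetic overview**
1. Feature: in ring A the oxygenated C3, the quaternary C4 (Me, CO2Me), C5 (H) and the quaternary C10 (Me) are contiguous. This array maps onto a 2-silyloxy diene ester C1=C2–C3(OSi)=C4(Me)CO2Me joined to an α-methyl enal C5=C10 whose formyl carbon is C9.
2. Ring A is made first, by an enantioselective Diels–Alder reaction that forms C4–C5 and C1–C10. The adduct holds C3 as a silyl enol ether, C9 as an aldehyde and C6–C7–C8≡C17 as a butynyl arm.
3. Ring B is made second: C9–C11 by addition of the C11–C15 Grignard reagent to the aldehyde, then C8–C9 and the C8(17) methylene by 6-exo-dig cyclisation of the C9 radical released from a xanthate.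
4. End game: enol ether → C3 ketone → axial 3α-alcohol (bulky borohydride) → acetate, then release of the C15 alcohol.
5. Building blocks: diene from methyl propionate and acrolein, enynal from pent-4-yn-1-ol, side-chain bromide from a butynyl silyl ether by carboalumination.

Key step: step 6

Assumption: labdane numbering is used for every intermediate; the sense of induction in step 6 is assigned from the formyl C–H···O binding model of the oxazaborolidinium cation, which points to the (R)-diphenylprolinol-derived catalyst, and the enantiomeric catalyst is equally available should the sense prove opposite.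

**Step 1**
Reactants: 1 methyl propionate; 2 acrolein
Product: 4 methyl 3-hydroxy-2-methylpent-4-enoate (racemic syn/anti mixture), via lithium enolate of methyl propionate 3 (not isolated)
Conditions: LiN(i-Pr)2 (LDA), THF, −78 °C; then 2, −78 °C; AcOH quench
Reagents that add atoms: none
Why: The kinetic ester enolate adds 1,2 to the enal at −78 °C (aldol addition), and both new stereocentres are erased in steps 2 and 3, so their ratio does not matter.

**Step 2**
Reactants: 4 methyl 3-hydroxy-2-methylpent-4-enoate
Product: 5 methyl 2-methyl-3-oxopent-4-enoate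
Conditions: Dess–Martin periodinane, CH2Cl2, 0 °C → rt; used at once
Reagents that add atoms: none
Why: Dess–Martin oxidation of the secondary allylic alcohol under neutral conditions gives the vinyl ketone (a 2-methyl Nazarov reagent) in the absence of base, which would start its Michael oligomerisation.

**Step 3**
Reactants: 5 methyl 2-methyl-3-oxopent-4-enoate
Product: 7 methyl (2Z)-3-(tert-butyldimethylsilyloxy)-2-methylpenta-2,4-dienoate, via chelated sodium enolate 6 (not isolated)
Conditions: NaN(SiMe3)2, THF, −78 °C (5 added to the base); TBSOTf, −78 → 0 °C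
Reagents that add atoms: tert-butyldimethylsilyl triflate (TBSOTf), CC(C)(C)[Si](C)(C)OS(=O)(=O)C(F)(F)F
Why: Deprotonation between the two carbonyl groups gives the U-shaped sodium chelate, and O-silylation of the ketone oxygen in this chelate (enol silylation of a β-keto ester) leaves the silyloxy group cis to the ester, which is the Z geometry.

**Step 4**
Reactants: 8 pent-4-yn-1-ol
Product: 9 pent-4-ynal
Conditions: Dess–Martin periodinane, CH2Cl2, 0 °C → rt; solution used directly
Reagents that add atoms: none
Why: Dess–Martin oxidation takes the primary alcohol to the aldehyde without over-oxidation and leaves the terminal alkyne untouched; the volatile aldehyde is not concentrated.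

**Step 5**
Reactants: 9 pent-4-ynal; 10 2-(triphenylphosphoranylidene)propanal
Product: 11 (E)-2-methylhept-2-en-6-ynal
Conditions: CH2Cl2, 40 °C
Reagents that add atoms: none
Why: The stabilised formyl ylide olefinates the aliphatic aldehyde (Wittig reaction) much faster than the conjugated product aldehyde and gives the E trisubstituted enal, in which formyl group and chain are trans.

**Step 6**
Reactants: 7 methyl (2Z)-3-(tert-butyldimethylsilyloxy)-2-methylpenta-2,4-dienoate (1.5 equiv); 11 (E)-2-methylhept-2-en-6-ynal
Product: 12 methyl 6-(but-3-ynyl)-2-(tert-butyldimethylsilyloxy)-5-formyl-1,5-dimethylcyclohex-2-ene-1-carboxylate (labdane sense: 4β-CO2Me/4α-Me/5α-H/10β-Me/10α-CHO)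
Conditions: (R)-B-(o-tolyl)-α,α-diphenylprolinol oxazaborolidine (20 mol %), Tf2NH (18 mol %), CH2Cl2, −78 → −40 °C
Reagents that add atoms: none
Why: The boron cation binds the formyl oxygen of the s-trans enal and lowers its LUMO, and the silyl dienol ether adds in a concerted but strongly asynchronous normal-demand [4+2] in which its nucleophilic enol-ether carbon C4 bonds to the enal β-carbon C5 ahead of C1–C10; the closest known reaction type is the oxazaborolidinium-catalysed Diels–Alder reaction of 2-silyloxydienes with α-methyl enals. Ring A is closed by the intermolecular cycloaddition itself (two σ bonds formed suprafacially on each partner), which delivers the cyclohexene as a silyl enol ether, a latent C3 ketone. C5 and C10 are set relative to each other by the E geometry of the enal (C10 methyl cis to the butynyl arm, formyl trans), and C4 relative to them by the Z geometry of the diene, whose ester is the outside terminus substituent, together with a formyl-exo approach that places the ester cis to the C10 methyl. The absolute configuration comes from the catalyst, which by the formyl C–H···O binding model shields one enal face and leaves the Si face of C10 (Re face of C5) open. The step needs regioselectivity, formyl-exo selectivity and face selectivity: the first follows from the match of the donor terminus C4 with the acceptor carbon C5, the second is expected from the α-methyl group and the bulky Lewis acid on the formyl group, which disfavour the formyl-endo arrangement, and the third from the chiral cation. The inside methyl group on C4 slows the reaction, which is why the strongly activating cationic Lewis acid and an excess of diene are used.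

**Step 7**
Reactants: 13 tert-butyl(but-3-yn-1-yloxy)dimethylsilane
Product: 16 (E)-5-(tert-butyldimethylsilyloxy)-3-methylpent-2-en-1-ol, via (E)-alkenyldimethylalane 14 (not isolated), via lithium butyl(alkenyl)dimethylalanate 15 (not isolated)
Conditions: Me3Al, Cp2ZrCl2 (20 mol %), CH2Cl2, 0 °C → rt; volatiles removed; n-BuLi, hexane/THF, −78 → 0 °C; (CH2O)n, rt; cold 1 M HCl
Reagents that add atoms: trimethylaluminium, C[Al](C)C; paraformaldehyde (as formaldehyde), C=O
Why: Zirconium-catalysed carboalumination (Negishi) adds methyl and aluminium syn across the terminal alkyne with methyl on the internal carbon, and the derived alanate is hydroxymethylated by formaldehyde with retention, which fixes the E trisubstituted olefin (later C13=C14).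

**Step 8**
Reactants: 16 (E)-5-(tert-butyldimethylsilyloxy)-3-methylpent-2-en-1-ol
Product: 17 (E)-5-(tert-butyldimethylsilyloxy)-1-(tert-butyldiphenylsilyloxy)-3-methylpent-2-ene
Conditions: TBDPSCl, imidazole, CH2Cl2, rt
Reagents that add atoms: tert-butyldiphenylsilyl chloride (TBDPSCl), CC(C)(C)[Si](Cl)(c1ccccc1)c1ccccc1
Why: Imidazole-promoted silylation of the unhindered primary allylic alcohol installs the robust TBDPS ether that has to outlast steps 9 to 16.

**Step 9**
Reactants: 17 (E)-5-(tert-butyldimethylsilyloxy)-1-(tert-butyldiphenylsilyloxy)-3-methylpent-2-ene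
Product: 18 (E)-5-(tert-butyldiphenylsilyloxy)-3-methylpent-3-en-1-ol
Conditions: PPTS (cat.), EtOH, rt
Reagents that add atoms: none
Why: Mildly acidic ethanolysis removes the primary TBS ether far faster than the bulkier, more acid-stable primary TBDPS ether, a standard selective desilylation.

**Step 10**
Reactants: 18 (E)-5-(tert-butyldiphenylsilyloxy)-3-methylpent-3-en-1-ol
Product: 19 (E)-(5-bromo-3-methylpent-2-enyloxy)(tert-butyl)diphenylsilane
Conditions: CBr4, PPh3, CH2Cl2, 0 °C
Reagents that add atoms: carbon tetrabromide, BrC(Br)(Br)Br
Why: Appel bromination converts the primary homoallylic alcohol into the bromide by SN2 displacement of the oxyphosphonium group under neutral conditions, without touching the allylic silyl ether or the olefin geometry.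

**Step 11**
Reactants: 12 Diels–Alder adduct (aldehyde); 19 (E)-(5-bromo-3-methylpent-2-enyloxy)(tert-butyl)diphenylsilane (2 equiv)
Product: 21 methyl 6-(but-3-ynyl)-2-(tert-butyldimethylsilyloxy)-5-[(E)-6-(tert-butyldiphenylsilyloxy)-1-hydroxy-4-methylhex-4-enyl]-1,5-dimethylcyclohex-2-ene-1-carboxylate (both C9 epimers), via alkylmagnesium bromide 20 (not isolated)
Conditions: 19, Mg, THF, 25 °C; then 12, THF, −78 → −20 °C; H2O
Reagents that add atoms: none
Why: Addition of the primary alkylmagnesium bromide to the non-enolisable neopentyl aldehyde (Grignard addition) is faster at low temperature than deprotonation of the terminal alkyne or attack on the hindered quaternary ester and leaves the silyl enol ether untouched; the new C9 carbinol centre forms unselectively, which is harmless because C9 becomes a planar radical in step 13.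

**Step 12**
Reactants: 21 C9 carbinol (both epimers)
Product: 23 O-alkyl S-methyl xanthate of carbinol 21 (both C9 epimers), via sodium dithiocarbonate salt 22 (not isolated)
Conditions: NaN(SiMe3)2, THF, −78 °C; CS2, → 0 °C; MeI, 0 °C → rt
Reagents that add atoms: carbon disulfide, S=C=S; iodomethane, CI
Why: The alkoxide, formed selectively over the far less acidic alkyne C–H, adds to CS2 and the dithiocarbonate salt is S-methylated (xanthate formation for a Barton–McCombie sequence) under conditions that the silyl enol ether, the ester and the silyl ether tolerate.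

**Step 13**
Reactants: 23 xanthate
Product: 24 methyl (13E)-3-(tert-butyldimethylsilyloxy)-15-(tert-butyldiphenylsilyloxy)labda-2,8(17),13-trien-19-oate
Conditions: Bu3SnH + AIBN (syringe pump, 8 h), PhH (0.005 M), 80 °C
Reagents that add atoms: none
Why: Stannyl radical attack on the thiocarbonyl group and C9–O scission (Barton–McCombie) give the secondary C9 radical, which closes 6-exo-dig onto C8 of the butynyl arm through a chair transition state that is trans-fused because the C6 and C9 arms are trans-diequatorial on ring A; the C11 chain sits pseudo-equatorial so that H-9 ends up α, and the vinyl radical takes hydrogen from Bu3SnH to leave the C8(17) methylene, the stannane being kept dilute so that ring closure can outrun direct reduction.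

**Step 14**
Reactants: 24 bicyclic silyl enol ether
Product: 25 methyl (13E)-15-(tert-butyldiphenylsilyloxy)-3-oxolabda-8(17),13-dien-19-oate
Conditions: 1 M aq HCl, THF, 0 °C → rt
Reagents that add atoms: none
Why: Dilute acid protonates the enol ether at C2 and water removes the silyl group (silyl enol ether hydrolysis), unveiling the C3 ketone next to the quaternary, non-epimerisable C4 while the primary TBDPS ether, the exocyclic methylene and the ester are stable to these conditions.

**Step 15**
Reactants: 25 C3 ketone
Product: 26 methyl (13E)-15-(tert-butyldiphenylsilyloxy)-3α-hydroxylabda-8(17),13-dien-19-oate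
Conditions: LiBH(s-Bu)3 (L-Selectride), THF, −78 °C; H2O
Reagents that add atoms: none
Why: The bulky trialkylborohydride cannot use the axial α trajectory past H-1α and H-5α and delivers hydride along the equatorial path (Selectride reduction of a cyclohexanone), which gives the axial 3α-alcohol, while the hindered axial ester and the olefins are not reduced at −78 °C.

**Step 16**
Reactants: 26 3α-alcohol
Product: 27 methyl (13E)-3α-acetoxy-15-(tert-butyldiphenylsilyloxy)labda-8(17),13-dien-19-oate
Conditions: Ac2O, DMAP, pyridine, 40 °C
Reagents that add atoms: acetic anhydride, CC(=O)OC(C)=O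
Why: DMAP-catalysed acylation overcomes the hindrance of the axial alcohol next to the quaternary C4, and no other free hydroxyl group is present.

**Step 17**
Reactants: 27 acetate
Product: 28 methyl (13E)-3α-acetoxy-15-hydroxylabda-8(17),13-dien-19-oate (CNP0164591.1)
Conditions: HF·pyridine, pyridine/THF, 0 °C → rt
Reagents that add atoms: none
Why: Fluoride cleaves the Si–O bond of the primary TBDPS ether (desilylation) under buffered, weakly acidic conditions that leave the acetate, the methyl ester and the exocyclic olefin untouched.

**Compound list**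
1 | methyl propionate | CCC(=O)OC | starting material
2 | acrolein | C=CC=O | starting material
3 | lithium enolate of methyl propionate (geometry immaterial) | [Li+].CC=C([O-])OC | intermediate
4 | methyl 3-hydroxy-2-methylpent-4-enoate (racemic syn/anti mixture) | C=CC(O)C(C)C(=O)OC | intermediate
5 | methyl 2-methyl-3-oxopent-4-enoate | C=CC(=O)C(C)C(=O)OC | intermediate
6 | chelated sodium (Z)-enolate of 5 | [Na+].C=C/C([O-])=C(\C)C(=O)OC | intermediate
7 | methyl (2Z)-3-(tert-butyldimethylsilyloxy)-2-methylpenta-2,4-dienoate | C=C/C(O[Si](C)(C)C(C)(C)C)=C(\C)C(=O)OC | intermediate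
8 | pent-4-yn-1-ol | C#CCCCO | starting material
9 | pent-4-ynal | C#CCCC=O | intermediate
10 | 2-(triphenylphosphoranylidene)propanal | CC(C=O)=P(c1ccccc1)(c1ccccc1)c1ccccc1 | starting material
11 | (E)-2-methylhept-2-en-6-ynal | O=C/C(C)=C/CCC#C | intermediate
12 | ring-A adduct, methyl 6-(but-3-ynyl)-2-(tert-butyldimethylsilyloxy)-5-formyl-1,5-dimethylcyclohex-2-ene-1-carboxylate (4β-CO2Me, 4α-Me, 5α-H, 10β-Me, 10α-CHO) | C#CCC[C@@H]1[C@@](C)(C=O)CC=C(O[Si](C)(C)C(C)(C)C)[C@]1(C)C(=O)OC | intermediate
13 | tert-butyl(but-3-yn-1-yloxy)dimethylsilane | C#CCCO[Si](C)(C)C(C)(C)C | starting material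
14 | (E)-[4-(tert-butyldimethylsilyloxy)-2-methylbut-1-enyl]dimethylalane | C[Al](C)/C=C(\C)CCO[Si](C)(C)C(C)(C)C | intermediate
15 | lithium butyl[(E)-4-(tert-butyldimethylsilyloxy)-2-methylbut-1-enyl]dimethylalanate | [Li+].CCCC[Al-](C)(C)/C=C(\C)CCO[Si](C)(C)C(C)(C)C | intermediate
16 | (E)-5-(tert-butyldimethylsilyloxy)-3-methylpent-2-en-1-ol | OC/C=C(\C)CCO[Si](C)(C)C(C)(C)C | intermediate
17 | (E)-5-(tert-butyldimethylsilyloxy)-1-(tert-butyldiphenylsilyloxy)-3-methylpent-2-ene | CC(C)(C)[Si](C)(C)OCC/C(C)=C/CO[Si](c1ccccc1)(c1ccccc1)C(C)(C)C | intermediate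
18 | (E)-5-(tert-butyldiphenylsilyloxy)-3-methylpent-3-en-1-ol | OCC/C(C)=C/CO[Si](c1ccccc1)(c1ccccc1)C(C)(C)C | intermediate
19 | (E)-(5-bromo-3-methylpent-2-enyloxy)(tert-butyl)diphenylsilane | BrCC/C(C)=C/CO[Si](c1ccccc1)(c1ccccc1)C(C)(C)C | intermediate
20 | (E)-[5-(tert-butyldiphenylsilyloxy)-3-methylpent-3-enyl]magnesium bromide | Br[Mg]CC/C(C)=C/CO[Si](c1ccccc1)(c1ccccc1)C(C)(C)C | intermediate
21 | C9 carbinol (both C9 epimers), adduct 12 with CHO converted into CH(OH)CH2CH2C(Me)=CHCH2OTBDPS | C#CCC[C@@H]1[C@@](C)(C(O)CC/C(C)=C/CO[Si](c2ccccc2)(c2ccccc2)C(C)(C)C)CC=C(O[Si](C)(C)C(C)(C)C)[C@]1(C)C(=O)OC | intermediate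
22 | sodium O-alkyl dithiocarbonate of 21 | C#CCC[C@@H]1[C@@](C)(C(OC(=S)[S-])CC/C(C)=C/CO[Si](c2ccccc2)(c2ccccc2)C(C)(C)C)CC=C(O[Si](C)(C)C(C)(C)C)[C@]1(C)C(=O)OC.[Na+] | intermediate
23 | O-alkyl S-methyl xanthate of 21 (both C9 epimers) | C#CCC[C@@H]1[C@@](C)(C(OC(=S)SC)CC/C(C)=C/CO[Si](c2ccccc2)(c2ccccc2)C(C)(C)C)CC=C(O[Si](C)(C)C(C)(C)C)[C@]1(C)C(=O)OC | intermediate
24 | methyl (13E)-3-(tert-butyldimethylsilyloxy)-15-(tert-butyldiphenylsilyloxy)labda-2,8(17),13-trien-19-oate | C=C1CC[C@@H]2[C@](C)(CC=C(O[Si](C)(C)C(C)(C)C)[C@]2(C)C(=O)OC)[C@H]1CC/C(C)=C/CO[Si](c1ccccc1)(c1ccccc1)C(C)(C)C | intermediate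
25 | methyl (13E)-15-(tert-butyldiphenylsilyloxy)-3-oxolabda-8(17),13-dien-19-oate | C=C1CC[C@@H]2[C@](C)(CCC(=O)[C@]2(C)C(=O)OC)[C@H]1CC/C(C)=C/CO[Si](c1ccccc1)(c1ccccc1)C(C)(C)C | intermediate
26 | methyl (13E)-15-(tert-butyldiphenylsilyloxy)-3α-hydroxylabda-8(17),13-dien-19-oate | C=C1CC[C@@H]2[C@](C)(CC[C@@H](O)[C@]2(C)C(=O)OC)[C@H]1CC/C(C)=C/CO[Si](c1ccccc1)(c1ccccc1)C(C)(C)C | intermediate
27 | methyl (13E)-3α-acetoxy-15-(tert-butyldiphenylsilyloxy)labda-8(17),13-dien-19-oate | C=C1CC[C@@H]2[C@](C)(CC[C@@H](OC(C)=O)[C@]2(C)C(=O)OC)[C@H]1CC/C(C)=C/CO[Si](c1ccccc1)(c1ccccc1)C(C)(C)C | intermediate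
28 | methyl (13E)-3α-acetoxy-15-hydroxylabda-8(17),13-dien-19-oate (CNP0164591.1) | C=C1CC[C@@H]2[C@](C)(CC[C@@H](OC(C)=O)[C@]2(C)C(=O)OC)[C@H]1CC/C(C)=C/CO | target

**Step count**
Total: 17 steps. Longest linear sequence: 11 steps (steps 1–3, 6, 11–17; the branch 7–10, 11–17 is equally long).

**Steps most likely to fail**

1. Step 6. The cycloaddition may stall because the inside methyl group on C4 keeps the diene out of the s-cis form. It may also be diverted into Mukaiyama aldol addition at the formyl group, discriminate poorly between formyl-exo and formyl-endo approach, or lose enol-ether geometry by silyl migration before reaction. Fallback, setting out from enal 11 (with methyl acetate and acrolein 2) and returning at adduct 12: the C4 methyl group is left out of the cycloaddition and installed afterwards. Methyl acetate and 2 are taken through the operations of steps 1 to 3 to methyl 3-hydroxypent-4-enoate F1, methyl 3-oxopent-4-enoate F2 and methyl (2Z)-3-(tert-butyldimethylsilyloxy)penta-2,4-dienoate F3. This diene has a CH terminus with the ester outside and is far more reactive; it is combined with 11 under the catalyst of step 6 to give the C4-unmethylated adduct F4, whose C4 configuration is immaterial. Dilute aqueous HCl in THF gives the β-keto ester aldehyde F5. C-Methylation with K2CO3 and MeI in acetone then gives the 3-oxo aldehyde F6; the electrophile should enter C4 from the α face, anti to the C5 butynyl arm and to the axial C10 methyl, the usual course of alkylation of 3-oxo-4-carbomethoxy systems towards the axial-ester series. Silylation with TBSOTf and Et3N, where enolisation is possible only towards C2, returns 12.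

2. Step 13. The C9 radical may be reduced before it closes, or may take hydrogen by 1,5-transfer from the propargylic C7 or the allylic C16 position. The vinyl radical may abstract the allylic C12 hydrogen and scramble the C13 olefin, and control at C9 may be poor. Fallback, setting out from aldehyde 12 and bromide 19 and returning at ketone 25: the polarity of the ring closure is reversed, with the radical on C8 and the olefin at C9. Bromide 19 and PPh3 in MeCN at reflux give the phosphonium bromide F7. Its ylide (NaN(SiMe3)2, THF, −78 °C → rt) converts 12 by Wittig reaction into the (Z)-C9=C11 enyne F8. Bu3SnH and AIBN in benzene at 80 °C add a stannyl radical reversibly to C17; the C8 vinyl radical has no hydrogen in a 1,5 relationship and closes 6-exo onto C9 (hydrostannylative enyne cyclisation, side chain pseudo-equatorial), giving the exocyclic vinylstannane F9. Aqueous HCl in THF removes the stannyl group by ipso-protonation and hydrolyses the enol ether in the same operation, giving 25.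

3. Step 3. The vinyl ketone may oligomerise anionically while the enolate is being formed, and the Z geometry may be eroded. Fallback, setting out from lithium enolate 3 (from methyl propionate 1) and returning at diene 7: the vinyl group is carried in masked form. Enolate 3 (2 equiv) is C-acylated with 3-chloropropanoyl chloride at −78 °C to methyl 5-chloro-2-methyl-3-oxopentanoate F10. This is silylated through its sodium chelate as in step 3 to methyl (2Z)-3-(tert-butyldimethylsilyloxy)-5-chloro-2-methylpent-2-enoate F11. DBU in CH2Cl2 then eliminates HCl and unveils the vinyl group, giving 7.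

**Further compounds**
F1 | step 6 | methyl 3-hydroxypent-4-enoate (racemic) | C=CC(O)CC(=O)OC
F2 | step 6 | methyl 3-oxopent-4-enoate | C=CC(=O)CC(=O)OC
F3 | step 6 | methyl (2Z)-3-(tert-butyldimethylsilyloxy)penta-2,4-dienoate | C=C/C(O[Si](C)(C)C(C)(C)C)=C/C(=O)OC
F4 | step 6 | methyl 6-(but-3-ynyl)-2-(tert-butyldimethylsilyloxy)-5-formyl-5-methylcyclohex-2-ene-1-carboxylate (C4 epimers) | C#CCC[C@@H]1[C@@](C)(C=O)CC=C(O[Si](C)(C)C(C)(C)C)C1C(=O)OC
F5 | step 6 | methyl 6-(but-3-ynyl)-5-formyl-5-methyl-2-oxocyclohexane-1-carboxylate (C4 epimers) | C#CCC[C@@H]1[C@@](C)(C=O)CCC(=O)C1C(=O)OC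
F6 | step 6 | methyl 6-(but-3-ynyl)-5-formyl-1,5-dimethyl-2-oxocyclohexane-1-carboxylate (4β-CO2Me, 4α-Me) | C#CCC[C@@H]1[C@@](C)(C=O)CCC(=O)[C@]1(C)C(=O)OC
F7 | step 13 | (E)-[5-(tert-butyldiphenylsilyloxy)-3-methylpent-3-enyl]triphenylphosphonium bromide | [Br-].CC(C)(C)[Si](c1ccccc1)(c1ccccc1)OC/C=C(\C)CC[P+](c1ccccc1)(c1ccccc1)c1ccccc1
F8 | step 13 | (Z)-C9=C11 enyne, adduct 12 with CHO converted into CH=CHCH2C(Me)=CHCH2OTBDPS | C#CCC[C@@H]1[C@@](C)(/C=C\C/C(C)=C/CO[Si](c2ccccc2)(c2ccccc2)C(C)(C)C)CC=C(O[Si](C)(C)C(C)(C)C)[C@]1(C)C(=O)OC
F9 | step 13 | 17-(tributylstannyl) derivative of 24 (vinylstannane, geometry at C17 immaterial) | CCCC[Sn](CCCC)(CCCC)C=C1CC[C@@H]2[C@](C)(CC=C(O[Si](C)(C)C(C)(C)C)[C@]2(C)C(=O)OC)[C@H]1CC/C(C)=C/CO[Si](c1ccccc1)(c1ccccc1)C(C)(C)C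
F10 | step 3 | methyl 5-chloro-2-methyl-3-oxopentanoate | ClCCC(=O)C(C)C(=O)OC
F11 | step 3 | methyl (2Z)-3-(tert-butyldimethylsilyloxy)-5-chloro-2-methylpent-2-enoate | ClCC/C(O[Si](C)(C)C(C)(C)C)=C(\C)C(=O)OC
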